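## Retrosynthetic overview
1. Target ⇒ hexa-O-benzyl (2S)-flavanone, with neutral global hydrogenolysis as the last step. The S enantiomer is taken from the racemic protected flavanone by asymmetric transfer hydrogenation run as a kinetic resolution.
2. Ring C is the only ring that is built, and it is built last. It comes from oxa-Michael closure of a 2'-hydroxychalcone in which only the phenol next to the three-ring chain is free (MOM versus Bn), which fixes the C8/C6 pattern.
3. Key C–C bond (flavanone C2–C3) ⇒ intermolecular Claisen–Schmidt aldol condensation of the hexasubstituted acetophenone with benzaldehyde.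
4. Acetophenone ⇒ phloroacetophenone by 4,6-di-O-benzylation, bromination ortho to the chelated OH, iodination of the last CH, then two site-selective Negishi benzylations (iodide first, bromide second).
5. Three-ring chain ⇒ iterative benzyl–aryl Suzuki couplings (CHO → CH2OH → CH2Cl) of one boronate made from 5-bromosalicylaldehyde, starting from salicylaldehyde.

Assumption: CIP analysis of the given SMILES gives C2 = S, the only stereocentre, and all listed starting materials and reagents are taken as commercial.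

Notation: Bn = benzyl. MOM = methoxymethyl. D = 2-(benzyloxy)benzyl. T = 2-(benzyloxy)-5-{2-(benzyloxy)-5-[2-(benzyloxy)benzyl]benzyl}benzyl, the protected three-ring chain.

## Route

Step 1
Reactants: 1 salicylaldehyde
Product: 2 2-(benzyloxy)benzaldehyde
Conditions: BnBr (1.1 equiv), K2CO3 (1.5 equiv), DMF, 25 °C
Reagents that add atoms: benzyl bromide, BrCc1ccccc1
Why: Williamson ether synthesis on an acidic phenol, with the aldehyde inert to carbonate.

Step 2
Reactants: 2 2-(benzyloxy)benzaldehyde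
Product: 3 [2-(benzyloxy)phenyl]methanol
Conditions: NaBH4, MeOH/THF, 0 °C
Reagents that add atoms: none
Why: Borohydride reduction of an aromatic aldehyde is clean and leaves the benzyl ether untouched.

Step 3
Reactants: 3 [2-(benzyloxy)phenyl]methanol
Product: 4 1-(benzyloxy)-2-(chloromethyl)benzene
Conditions: SOCl2 (1.2 equiv), CH2Cl2, 0 → 25 °C
Reagents that add atoms: thionyl chloride, O=S(Cl)Cl
Why: Chlorodehydroxylation through the chlorosulfite gives a benzylic chloride that stores better than the bromide and serves both the Suzuki and the zinc chemistry.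

Step 4
Reactants: 5 5-bromo-2-hydroxybenzaldehyde
Product: 6 2-(benzyloxy)-5-bromobenzaldehyde
Conditions: BnBr (1.1 equiv), K2CO3 (1.5 equiv), DMF, 25 °C
Reagents that add atoms: benzyl bromide, BrCc1ccccc1
Why: Williamson ether synthesis, as in step 1.

Step 5
Reactants: 6 2-(benzyloxy)-5-bromobenzaldehyde
Product: 7 2-(benzyloxy)-5-(4,4,5,5-tetramethyl-1,3,2-dioxaborolan-2-yl)benzaldehyde
Conditions: B2pin2 (1.1 equiv), PdCl2(dppf) (3 mol %), KOAc (3 equiv), 1,4-dioxane, 85 °C
Reagents that add atoms: bis(pinacolato)diboron, CC1(C)OB(OC1(C)C)B1OC(C)(C)C(C)(C)O1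
Why: Miyaura borylation of an unhindered aryl bromide tolerates the aldehyde, and the weak base KOAc prevents Suzuki homocoupling.

Step 6
Reactants: 4 1-(benzyloxy)-2-(chloromethyl)benzene; 7 2-(benzyloxy)-5-(4,4,5,5-tetramethyl-1,3,2-dioxaborolan-2-yl)benzaldehyde
Product: 8 2-(benzyloxy)-5-D-benzaldehyde
Conditions: Pd(OAc)2 (2 mol %), SPhos (4 mol %), K3PO4 (2.5 equiv), toluene/H2O 10:1, 80 °C
Reagents that add atoms: none
Why: In this Suzuki–Miyaura benzyl–aryl coupling the benzylic chloride adds readily to zerovalent palladium and has no β-hydrogen, so the diarylmethane forms para to the OBn group of the new ring.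

Step 7
Reactants: 8 2-(benzyloxy)-5-D-benzaldehyde
Product: 9 [2-(benzyloxy)-5-D-phenyl]methanol
Conditions: NaBH4, MeOH/THF, 0 °C
Reagents that add atoms: none
Why: Borohydride reduction, as in step 2.

Step 8
Reactants: 9 [2-(benzyloxy)-5-D-phenyl]methanol
Product: 10 1-(benzyloxy)-2-(chloromethyl)-4-D-benzene
Conditions: SOCl2 (1.2 equiv), CH2Cl2, 0 → 25 °C
Reagents that add atoms: thionyl chloride, O=S(Cl)Cl
Why: Chlorodehydroxylation as in step 3, and without a Lewis acid the aryl ethers and the diarylmethane are inert.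

Step 9
Reactants: 10 1-(benzyloxy)-2-(chloromethyl)-4-D-benzene; 7 2-(benzyloxy)-5-(4,4,5,5-tetramethyl-1,3,2-dioxaborolan-2-yl)benzaldehyde
Product: 11 T-aldehyde, 2-(benzyloxy)-5-{2-(benzyloxy)-5-[2-(benzyloxy)benzyl]benzyl}benzaldehyde
Conditions: Pd(OAc)2 (2 mol %), SPhos (4 mol %), K3PO4 (2.5 equiv), toluene/H2O 10:1, 80 °C
Reagents that add atoms: none
Why: This second round of the same Suzuki–Miyaura benzyl–aryl coupling adds the third ring with the same ortho/para connectivity.

Step 10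
Reactants: 11 T-aldehyde
Product: 12 T-OH, the benzylic alcohol of 11
Conditions: NaBH4, MeOH/THF, 0 °C
Reagents that add atoms: none
Why: Borohydride reduction, as in step 2.

Step 11
Reactants: 12 T-OH
Product: 13 T-Cl, the benzylic chloride of 12
Conditions: SOCl2 (1.2 equiv), CH2Cl2, 0 → 25 °C
Reagents that add atoms: thionyl chloride, O=S(Cl)Cl
Why: Chlorodehydroxylation, as in step 3.

Step 12
Reactants: 14 1-(2,4,6-trihydroxyphenyl)ethanone
Product: 15 1-[2,4-bis(benzyloxy)-6-hydroxyphenyl]ethanone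
Conditions: BnBr (2.05 equiv), K2CO3 (2.2 equiv), DMF, 25 → 60 °C
Reagents that add atoms: benzyl bromide, BrCc1ccccc1
Why: In this Williamson ether synthesis one ortho phenol stays hydrogen-bonded to the ketone and is not alkylated, which marks the future O1.

Step 13
Reactants: 15 1-[2,4-bis(benzyloxy)-6-hydroxyphenyl]ethanone
Product: 16 1-[4,6-bis(benzyloxy)-3-bromo-2-hydroxyphenyl]ethanone
Conditions: NBS (1.0 equiv), CH2Cl2, −10 → 0 °C, dark
Reagents that add atoms: N-bromosuccinimide, O=C1CCC(=O)N1Br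
Why: Electrophilic aromatic substitution goes ortho to the free phenol, because C3 (between OH and OBn) is less crowded than C5 (between two OBn), and C3 is the future C8.

Step 14
Reactants: 16 1-[4,6-bis(benzyloxy)-3-bromo-2-hydroxyphenyl]ethanone
Product: 17 1-[4,6-bis(benzyloxy)-3-bromo-2-hydroxy-5-iodophenyl]ethanone
Conditions: NIS (1.1 equiv), TFA (0.2 equiv), MeCN, 25 °C, dark
Reagents that add atoms: N-iodosuccinimide, O=C1CCC(=O)N1I
Why: Electrophilic aromatic iodination has only one ring CH left, which is para to the free OH and ortho to two OBn groups, so no regiochemical question arises.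

Step 15
Reactants: 17 1-[4,6-bis(benzyloxy)-3-bromo-2-hydroxy-5-iodophenyl]ethanone
Product: 18 1-[4,6-bis(benzyloxy)-3-bromo-5-iodo-2-(methoxymethoxy)phenyl]ethanone
Conditions: NaH (1.2 equiv), MOMCl (1.3 equiv), DMF, 0 → 25 °C
Reagents that add atoms: chloromethyl methyl ether, COCCl
Why: O-alkylation of the sodium phenolate removes the acidic proton before the organozinc steps and gives a group orthogonal to benzyl.

Step 16
Reactants: 4 1-(benzyloxy)-2-(chloromethyl)benzene; 18 1-[4,6-bis(benzyloxy)-3-bromo-5-iodo-2-(methoxymethoxy)phenyl]ethanone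
Product: 20 1-[4,6-bis(benzyloxy)-3-bromo-5-D-2-(methoxymethoxy)phenyl]ethanone, via [2-(benzyloxy)benzyl]zinc chloride 19 (not isolated)
Conditions: (a) 4 (1.1 equiv), Zn dust, LiCl, THF, 25 °C; (b) 18, Pd(PPh3)4 (3 mol %), THF, 25 → 40 °C
Reagents that add atoms: none
Why: In this Negishi coupling zerovalent palladium with PPh3 inserts into the carbon–iodine bond far faster than into the electron-rich hindered carbon–bromine bond, and benzylic zinc reagents do not attack or enolise the ketone.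

Step 17
Reactants: 13 T-Cl; 20 1-[4,6-bis(benzyloxy)-3-bromo-5-D-2-(methoxymethoxy)phenyl]ethanone
Product: 22 1-[4,6-bis(benzyloxy)-5-D-2-(methoxymethoxy)-3-T-phenyl]ethanone, via T-zinc chloride 21 (not isolated)
Conditions: (a) 13 (1.3 equiv), Zn dust, LiCl, THF, 25 °C; (b) 20, Pd(OAc)2 (3 mol %), SPhos (6 mol %), THF, 50 °C
Reagents that add atoms: none
Why: This Negishi coupling uses a bulky electron-rich biarylphosphine, which activates di-ortho-substituted aryl bromides and places the chain next to the OMOM group.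

Step 18 (key step)
Reactants: 22 1-[4,6-bis(benzyloxy)-5-D-2-(methoxymethoxy)-3-T-phenyl]ethanone; 23 benzaldehyde
Product: 25 (E)-1-[4,6-bis(benzyloxy)-5-D-2-(methoxymethoxy)-3-T-phenyl]-3-phenylprop-2-en-1-one, via racemic beta-hydroxy ketone 24 (not isolated)
Conditions: 23 (1.5 equiv), KOH (20 equiv), EtOH/THF 2:1, 25 → 40 °C, 24–48 h
Reagents that add atoms: none
Why: In this Claisen–Schmidt crossed aldol condensation the methyl ketone is the only enolisable partner and benzaldehyde the only reactive electrophile, and E1cB loss of water erases the transient carbinol centre to give the conjugated E-enone, with all ethers stable to base.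

Step 19
Reactants: 25 (E)-1-[4,6-bis(benzyloxy)-5-D-2-(methoxymethoxy)-3-T-phenyl]-3-phenylprop-2-en-1-one
Product: 26 (E)-1-[4,6-bis(benzyloxy)-5-D-2-hydroxy-3-T-phenyl]-3-phenylprop-2-en-1-one
Conditions: conc. HCl (cat.), MeOH/THF 1:1, 45 °C
Reagents that add atoms: none
Why: Acid-catalysed acetal solvolysis removes the MOM group ortho to the carbonyl, which is the most labile kind, and the six benzyl ethers survive.

Step 20
Reactants: 26 (E)-1-[4,6-bis(benzyloxy)-5-D-2-hydroxy-3-T-phenyl]-3-phenylprop-2-en-1-one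
Product: 27 rac-5,7-bis(benzyloxy)-6-D-8-T-2-phenylchroman-4-one
Conditions: NaOAc (10 equiv), EtOH/THF 3:1, reflux; recovered 26 is recycled
Reagents that add atoms: none
Why: Intramolecular oxa-Michael addition of the single free phenol closes ring C with the chain at C8, the twisted 6'-alkoxy chalcone favours the flavanone at equilibrium, and C2 is formed racemic at this stage.

Step 21
Reactants: 27 rac-5,7-bis(benzyloxy)-6-D-8-T-2-phenylchroman-4-one
Product: 28 (2S)-5,7-bis(benzyloxy)-6-D-8-T-2-phenylchroman-4-one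
Conditions: Cp*RhCl[(R,R)-TsDPEN] (1 mol %), HCO2H/Et3N 5:2, EtOAc, 30 °C, stopped at ca. 55 % conversion (chiral HPLC control), then SiO2 chromatography
Reagents that add atoms: none
Why: In this Noyori-type asymmetric transfer hydrogenation, run as a kinetic resolution, the (R,R)-catalyst delivers hydride to the face that gives a 4R carbinol, and that face is anti to the 2-phenyl group only in the (2R)-ketone, so the (2R)-ketone is reduced to its polar cis-alcohol and the (2S)-ketone is recovered in high ee.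

Step 22
Reactants: 28 (2S)-5,7-bis(benzyloxy)-6-D-8-T-2-phenylchroman-4-one
Product: 29 sarmentosumin A, (2S)-5,7-dihydroxy-6-(2-hydroxybenzyl)-8-(2-hydroxy-5-{2-hydroxy-5-[2-hydroxybenzyl]benzyl}benzyl)-2-phenylchroman-4-one
Conditions: H2 (1 atm), Pd/C (10 wt %), EtOAc/MeOH 1:1, 25 °C, stopped at full debenzylation
Reagents that add atoms: none
Why: Catalytic hydrogenolysis cleaves all six aryl benzyl ethers under neutral conditions, so there is no retro-oxa-Michael opening, which means no racemisation at C2 and no exchange of the C6/C8 groups, and the diarylmethanes and the ketone persist.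

## Compound list
1 | salicylaldehyde | O=Cc1ccccc1O | starting material
2 | 2-(benzyloxy)benzaldehyde | O=Cc1ccccc1OCc1ccccc1 | intermediate
3 | [2-(benzyloxy)phenyl]methanol | OCc1ccccc1OCc1ccccc1 | intermediate
4 | 1-(benzyloxy)-2-(chloromethyl)benzene | ClCc1ccccc1OCc1ccccc1 | intermediate
5 | 5-bromo-2-hydroxybenzaldehyde | O=Cc1cc(Br)ccc1O | starting material
6 | 2-(benzyloxy)-5-bromobenzaldehyde | O=Cc1cc(Br)ccc1OCc1ccccc1 | intermediate
7 | 2-(benzyloxy)-5-(4,4,5,5-tetramethyl-1,3,2-dioxaborolan-2-yl)benzaldehyde | O=Cc1cc(B2OC(C)(C)C(C)(C)O2)ccc1OCc1ccccc1 | intermediate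
8 | 2-(benzyloxy)-5-[2-(benzyloxy)benzyl]benzaldehyde | O=Cc1cc(Cc2ccccc2OCc2ccccc2)ccc1OCc1ccccc1 | intermediate
9 | {2-(benzyloxy)-5-[2-(benzyloxy)benzyl]phenyl}methanol | OCc1cc(Cc2ccccc2OCc2ccccc2)ccc1OCc1ccccc1 | intermediate
10 | 1-(benzyloxy)-4-[2-(benzyloxy)benzyl]-2-(chloromethyl)benzene | ClCc1cc(Cc2ccccc2OCc2ccccc2)ccc1OCc1ccccc1 | intermediate
11 | T-aldehyde, 2-(benzyloxy)-5-{2-(benzyloxy)-5-[2-(benzyloxy)benzyl]benzyl}benzaldehyde | O=Cc1cc(Cc2cc(Cc3ccccc3OCc3ccccc3)ccc2OCc2ccccc2)ccc1OCc1ccccc1 | intermediate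
12 | T-OH, benzylic alcohol of 11 | OCc1cc(Cc2cc(Cc3ccccc3OCc3ccccc3)ccc2OCc2ccccc2)ccc1OCc1ccccc1 | intermediate
13 | T-Cl, benzylic chloride of 12 | ClCc1cc(Cc2cc(Cc3ccccc3OCc3ccccc3)ccc2OCc2ccccc2)ccc1OCc1ccccc1 | intermediate
14 | 1-(2,4,6-trihydroxyphenyl)ethanone | CC(=O)c1c(O)cc(O)cc1O | starting material
15 | 1-[2,4-bis(benzyloxy)-6-hydroxyphenyl]ethanone | CC(=O)c1c(O)cc(OCc2ccccc2)cc1OCc1ccccc1 | intermediate
16 | 1-[4,6-bis(benzyloxy)-3-bromo-2-hydroxyphenyl]ethanone | CC(=O)c1c(O)c(Br)c(OCc2ccccc2)cc1OCc1ccccc1 | intermediate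
17 | 1-[4,6-bis(benzyloxy)-3-bromo-2-hydroxy-5-iodophenyl]ethanone | CC(=O)c1c(O)c(Br)c(OCc2ccccc2)c(I)c1OCc1ccccc1 | intermediate
18 | 1-[4,6-bis(benzyloxy)-3-bromo-5-iodo-2-(methoxymethoxy)phenyl]ethanone | CC(=O)c1c(OCOC)c(Br)c(OCc2ccccc2)c(I)c1OCc1ccccc1 | intermediate
19 | [2-(benzyloxy)benzyl]zinc chloride | Cl[Zn]Cc1ccccc1OCc1ccccc1 | intermediate
20 | 1-[4,6-bis(benzyloxy)-3-bromo-5-D-2-(methoxymethoxy)phenyl]ethanone | CC(=O)c1c(OCOC)c(Br)c(OCc2ccccc2)c(Cc2ccccc2OCc2ccccc2)c1OCc1ccccc1 | intermediate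
21 | T-zinc chloride | Cl[Zn]Cc1cc(Cc2cc(Cc3ccccc3OCc3ccccc3)ccc2OCc2ccccc2)ccc1OCc1ccccc1 | intermediate
22 | 1-[4,6-bis(benzyloxy)-5-D-2-(methoxymethoxy)-3-T-phenyl]ethanone | CC(=O)c1c(OCOC)c(Cc2cc(Cc3cc(Cc4ccccc4OCc4ccccc4)ccc3OCc3ccccc3)ccc2OCc2ccccc2)c(OCc2ccccc2)c(Cc2ccccc2OCc2ccccc2)c1OCc1ccccc1 | intermediate
23 | benzaldehyde | O=Cc1ccccc1 | starting material
24 | racemic beta-hydroxy ketone, 3-hydroxy-3-phenyl-1-aryl-propan-1-one with the aryl group of 22 | OC(CC(=O)c1c(OCOC)c(Cc2cc(Cc3cc(Cc4ccccc4OCc4ccccc4)ccc3OCc3ccccc3)ccc2OCc2ccccc2)c(OCc2ccccc2)c(Cc2ccccc2OCc2ccccc2)c1OCc1ccccc1)c1ccccc1 | intermediate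
25 | (E)-1-[4,6-bis(benzyloxy)-5-D-2-(methoxymethoxy)-3-T-phenyl]-3-phenylprop-2-en-1-one | O=C(/C=C/c1ccccc1)c1c(OCOC)c(Cc2cc(Cc3cc(Cc4ccccc4OCc4ccccc4)ccc3OCc3ccccc3)ccc2OCc2ccccc2)c(OCc2ccccc2)c(Cc2ccccc2OCc2ccccc2)c1OCc1ccccc1 | intermediate
26 | (E)-1-[4,6-bis(benzyloxy)-5-D-2-hydroxy-3-T-phenyl]-3-phenylprop-2-en-1-one | O=C(/C=C/c1ccccc1)c1c(O)c(Cc2cc(Cc3cc(Cc4ccccc4OCc4ccccc4)ccc3OCc3ccccc3)ccc2OCc2ccccc2)c(OCc2ccccc2)c(Cc2ccccc2OCc2ccccc2)c1OCc1ccccc1 | intermediate
27 | rac-5,7-bis(benzyloxy)-6-D-8-T-2-phenylchroman-4-one | O=C1CC(c2ccccc2)Oc2c(Cc3cc(Cc4cc(Cc5ccccc5OCc5ccccc5)ccc4OCc4ccccc4)ccc3OCc3ccccc3)c(OCc3ccccc3)c(Cc3ccccc3OCc3ccccc3)c(OCc3ccccc3)c21 | intermediate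
28 | (2S)-5,7-bis(benzyloxy)-6-D-8-T-2-phenylchroman-4-one | O=C1C[C@@H](c2ccccc2)Oc2c(Cc3cc(Cc4cc(Cc5ccccc5OCc5ccccc5)ccc4OCc4ccccc4)ccc3OCc3ccccc3)c(OCc3ccccc3)c(Cc3ccccc3OCc3ccccc3)c(OCc3ccccc3)c21 | intermediate
29 | sarmentosumin A | O=C1C[C@@H](c2ccccc2)Oc2c(Cc3cc(Cc4cc(Cc5ccccc5O)ccc4O)ccc3O)c(O)c(Cc3ccccc3O)c(O)c21 | target

## Step count and risks
Total step count: 22.

Longest linear sequence: 15 steps (1, 2, 3, 6, 7, 8, 9, 10, 11, 17, 18, 19, 20, 21, 22).

**Risk 1, step 17.** The aryl bromide sits on a fully substituted, electron-rich ring between two alkoxy groups, and it has to couple with a large benzylic zinc reagent. The likely failures are slow oxidative addition, protodebromination and homocoupling of 21.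

The fallback sets out from 15 and comes back at 22. It reverses the order of the two benzylations, so that the valuable chain meets an aryl iodide on a less crowded ring.
- 15 is iodinated ortho to the chelated phenol (I2, HIO3, EtOH/H2O, 40 °C) to 1-[4,6-bis(benzyloxy)-2-hydroxy-3-iodophenyl]ethanone F1.
- F1 is protected (NaH, MOMCl, DMF) as 1-[4,6-bis(benzyloxy)-3-iodo-2-(methoxymethoxy)phenyl]ethanone F2.
- Negishi coupling of F2 with zinc reagent 21 (Pd(OAc)2, SPhos, THF, 25 °C) gives 1-[4,6-bis(benzyloxy)-2-(methoxymethoxy)-3-T-phenyl]ethanone F3.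
- NBS in DMF at 0 °C in the dark brominates the only CH of the trioxygenated ring A, which is far more electron-rich than the mono-oxygenated chain rings. This gives 1-[4,6-bis(benzyloxy)-5-bromo-2-(methoxymethoxy)-3-T-phenyl]ethanone F4.
- A second Negishi coupling with the cheap zinc reagent 19 in excess (Pd(OAc)2, SPhos, THF, 50 °C) gives 22.

**Risk 2, step 21.** The ketone is flanked by the 5-OBn group and deactivated by two alkoxy donors. The reduction may therefore be slow, or the selectivity factor may be too low for high ee at acceptable recovery.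

The fallback sets out from 27 and comes back at 28. It replaces the chemical resolution by a physical one. Preparative supercritical-fluid chromatography of 27 on immobilised amylose tris(3,5-dimethylphenylcarbamate) (CO2/2-propanol) delivers 28 directly. The separately collected (2R)-5,7-bis(benzyloxy)-6-D-8-T-2-phenylchroman-4-one F5 is re-equilibrated with DBU in THF through chalcone 26 to 27 and injected again.

**Risk 3, step 22.** Six benzyl ethers must fall without hydrogenolysis of the benzylic C2–O1 bond, without ketone reduction and without racemisation of the free 5,7-dihydroxyflavanone.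

The fallback sets out from 28 and comes back at 29. It is a non-reductive Lewis acid debenzylation with BCl3 (12 equiv) and pentamethylbenzene (20 equiv) as benzyl cation scavenger in CH2Cl2 at −78 °C, quenched with MeOH at −78 °C. This cannot cleave C2–O1 reductively, prevents C-benzylation of the electron-rich rings and gives no new isolated compound.

## Further compounds
F1 | step 17 | 1-[4,6-bis(benzyloxy)-2-hydroxy-3-iodophenyl]ethanone | CC(=O)c1c(O)c(I)c(OCc2ccccc2)cc1OCc1ccccc1
F2 | step 17 | 1-[4,6-bis(benzyloxy)-3-iodo-2-(methoxymethoxy)phenyl]ethanone | CC(=O)c1c(OCOC)c(I)c(OCc2ccccc2)cc1OCc1ccccc1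
F3 | step 17 | 1-[4,6-bis(benzyloxy)-2-(methoxymethoxy)-3-T-phenyl]ethanone | CC(=O)c1c(OCOC)c(Cc2cc(Cc3cc(Cc4ccccc4OCc4ccccc4)ccc3OCc3ccccc3)ccc2OCc2ccccc2)c(OCc2ccccc2)cc1OCc1ccccc1
F4 | step 17 | 1-[4,6-bis(benzyloxy)-5-bromo-2-(methoxymethoxy)-3-T-phenyl]ethanone | CC(=O)c1c(OCOC)c(Cc2cc(Cc3cc(Cc4ccccc4OCc4ccccc4)ccc3OCc3ccccc3)ccc2OCc2ccccc2)c(OCc2ccccc2)c(Br)c1OCc1ccccc1
F5 | step 21 | (2R)-5,7-bis(benzyloxy)-6-D-8-T-2-phenylchroman-4-one | O=C1C[C@H](c2ccccc2)Oc2c(Cc3cc(Cc4cc(Cc5ccccc5OCc5ccccc5)ccc4OCc4ccccc4)ccc3OCc3ccccc3)c(OCc3ccccc3)c(Cc3ccccc3OCc3ccccc3)c(OCc3ccccc3)c21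
F0 | step 22 | none | none
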